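**Retrosynthetic overview**
- The target is the octanoate of an (R)-configured tertiary azaphilone alcohol; the ester C–O bond is made last, with octanoic acid built from heptyl bromide and CO2.
- The six-membered dione ring comes from a one-carbon α-ketol ring expansion (1,2-acyl shift) of an (S)-6-acetyl-6-hydroxycyclopenta[c]pyran-7-one; the acetyl carbon becomes C7 with its CH3 and OH, and the carbinol chirality is transferred.
- The acetyl carbinol comes from catalytic asymmetric α-hydroxylation of the 6-acetyl ketone, itself made by C-acetylation of the bicyclic ketone.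
- The pyran ring comes from Sonogashira coupling and 6-endo O-cyclization of non-1-yne (heptyl bromide plus acetylide) with the bromoformylation product of cyclopentane-1,3-dione.
- Ring order: five-membered carbocycle (bought), then the pyran, then expansion of the carbocycle from five to six members.

The enantiomer of the bis(oxazoline) ligand in Step 5 is chosen so that the (S)-carbinol is formed.

**Route**

Step 1
Reactants: 1 1-bromoheptane; 2 lithium acetylide–ethylenediamine complex (LiC≡CH·H2NCH2CH2NH2)
Product: 3 non-1-yne
Conditions: DMSO, 10 → 25 °C, 2 h; distil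
Reagents that add atoms: none
Why: SN2 alkylation of a metal acetylide by a primary bromide in a dipolar aprotic solvent (acetylide alkylation) is a standard entry to terminal alkynes and creates no stereocenter.

Step 2
Reactants: 4 cyclopentane-1,3-dione
Product: 5 2-bromo-5-oxocyclopent-1-ene-1-carbaldehyde
Conditions: PBr3 (2.5 equiv), DMF (3 equiv), CHCl3, 0 → 60 °C; then ice water
Reagents that add atoms: N,N-dimethylformamide CN(C)C=O (formyl carbon); phosphorus tribromide BrP(Br)Br (bromine); water O (aldehyde oxygen)
Why: In this Vilsmeier–Haack–Arnold bromoformylation the nucleophilic C2 of the enolized dione attacks the bromoiminium salt and the activated enol oxygen is displaced by bromide, as is established for indane-1,3-dione and dimedone; no stereocenter is formed.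

Step 3
Reactants: 5 2-bromo-5-oxocyclopent-1-ene-1-carbaldehyde; 3 non-1-yne
Product: 7 3-heptylcyclopenta[c]pyran-7(6H)-one, via enynal 6 (not isolated)
Conditions: PdCl2(PPh3)2 (3 mol %), CuI (6 mol %), Et3N (3 equiv), degassed MeCN, 0 → 23 °C, then 50 °C, 2 h, argon
Reagents that add atoms: none
Why: Sonogashira coupling of the vinylogous acyl bromide is followed by amine-mediated γ-deprotonation to the hydroxymethylene dienol, whose oxygen adds 6-endo-dig to the copper-activated alkyne at its conjugate (heptyl-bearing) carbon (cycloisomerization of the kind that closes azaphilone pyrans); no stereocenter is formed.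

Step 4
Reactants: 7 3-heptylcyclopenta[c]pyran-7(6H)-one
Product: 8 6-acetyl-3-heptylcyclopenta[c]pyran-7(6H)-one
Conditions: LiN(SiMe3)2 (2.2 equiv), THF, −78 °C; 1-acetylimidazole (1.2 equiv), −78 → 0 °C; AcOH quench
Reagents that add atoms: 1-acetylimidazole CC(=O)n1ccnc1
Why: C6 is the only enolizable position of 7, so its lithium enolate is C-acylated by the acyl imidazole (Claisen-type acylation) and the second equivalent of base traps the more acidic 1,3-diketone; C6 stays configurationally undefined because 8 is enolized.

Step 5
Reactants: 8 6-acetyl-3-heptylcyclopenta[c]pyran-7(6H)-one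
Product: 9 (S)-6-acetyl-3-heptyl-6-hydroxycyclopenta[c]pyran-7(6H)-one
Conditions: Ni(ClO4)2·6H2O (10 mol %), 4,6-dibenzofurandiyl-2,2'-bis(4-phenyloxazoline) (11 mol %, the enantiomer that furnishes the (S)-carbinol), racemic 2-(phenylsulfonyl)-3-phenyloxaziridine (1.2 equiv), 4 Å molecular sieves, CH2Cl2, 23 °C
Reagents that add atoms: 2-(phenylsulfonyl)-3-phenyloxaziridine O=S(=O)(c1ccccc1)N1OC1c1ccccc1
Why: In this Lewis acid-catalysed enantioselective α-hydroxylation of a 1,3-dicarbonyl (Davis-type oxaziridine oxidation) the diketonate is bound at two points to the chiral divalent-nickel complex, which exposes one enantioface of C6 to the oxidant and sets the (S)-carbinol.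

Step 6
Reactants: 9 (S)-6-acetyl-3-heptyl-6-hydroxycyclopenta[c]pyran-7(6H)-one
Product: 10 (R)-3-heptyl-7-hydroxy-7-methyl-6H-isochromene-6,8(7H)-dione
Conditions: Cu(OTf)2 (10 mol %), 4 Å molecular sieves, CH2Cl2, 23 → 40 °C, argon
Reagents that add atoms: none
Why: Proposed new method: a chelation-controlled α-ketol (acyloin) ring expansion in which divalent copper binds the tertiary hydroxyl and the acetyl carbonyl of 9 in a five-membered chelate and the ring carbonyl carbon, an acyl group that migrates readily, shifts suprafacially from the carbinol carbon to the acetyl carbon, so that the old carbinol carbon becomes the C6 ketone, the old acetyl carbon becomes C7 of 10 carrying OH and CH3, and the cyclopentenone grows into the six-membered hydroxy-dione; the shift should be driven by loss of five-ring strain and by conjugation of the new C6 carbonyl with the dienyl ether C5=C4a–C4=C3–O2, the syn-periplanar O–C–C=O geometry of the chelate converts the (S)-carbinol into (R)-C7, and the other chelated shift sequences (acetyl shift to the ring carbonyl first, or vinyl shift followed by methyl shift) are reversible and lead to the same constitution and configuration; the closest known reaction type is the Lewis acid α-ketol rearrangement used for D-homoannulation of 17-hydroxy-20-keto steroids and the acyl-migrating acyloin rearrangement of α-hydroxy-β-dicarbonyl compounds, which has not been shown as a five-to-six expansion of a pyran-fused acyl carbinol with transfer of central chirality.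

Step 7
Reactants: 1 1-bromoheptane
Product: 12 octanoic acid, via Grignard reagent 11 (not isolated)
Conditions: Mg turnings, THF, 40 °C; CO2 (dry ice), −40 → 0 °C; aq. HCl
Reagents that add atoms: carbon dioxide O=C=O
Why: Grignard formation and carboxylation with CO2 extend the seven-carbon bromide by one carbon to the eight-carbon acid; no stereocenter is formed.

Step 8
Reactants: 10 (R)-3-heptyl-7-hydroxy-7-methyl-6H-isochromene-6,8(7H)-dione; 12 octanoic acid
Product: 14 (R)-3-heptyl-7-methyl-6,8-dioxo-7,8-dihydro-6H-isochromen-7-yl octanoate, via octanoyl chloride 13 (not isolated)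
Conditions: 12, (COCl)2 (1.1 equiv), DMF (cat.), CH2Cl2, 0 → 23 °C, evaporate; then 10, Et3N (3 equiv), DMAP (0.2 equiv), CH2Cl2, 0 → 23 °C
Reagents that add atoms: none
Why: Acid chloride formation in the flask and DMAP-catalysed O-acylation of the hindered tertiary α-ketol (nucleophilic acyl-transfer catalysis, routine for azaphilone tertiary alcohols) form the ester without touching the C7–O bond, so the (R) configuration is retained.

**Compound list**

1 | 1-bromoheptane | CCCCCCCBr | starting material
2 | lithium acetylide–ethylenediamine complex | [Li+].[C-]#C.NCCN | starting material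
3 | non-1-yne | C#CCCCCCCC | intermediate
4 | cyclopentane-1,3-dione | O=C1CCC(=O)C1 | starting material
5 | 2-bromo-5-oxocyclopent-1-ene-1-carbaldehyde | O=CC1=C(Br)CCC1=O | intermediate
6 | 2-(non-1-yn-1-yl)-5-oxocyclopent-1-ene-1-carbaldehyde (enynal) | O=CC1=C(C#CCCCCCCC)CCC1=O | intermediate
7 | 3-heptylcyclopenta[c]pyran-7(6H)-one | CCCCCCCC1=CC2=CCC(=O)C2=CO1 | intermediate
8 | 6-acetyl-3-heptylcyclopenta[c]pyran-7(6H)-one (diketo tautomer drawn) | CCCCCCCC1=CC2=CC(C(C)=O)C(=O)C2=CO1 | intermediate
9 | (S)-6-acetyl-3-heptyl-6-hydroxycyclopenta[c]pyran-7(6H)-one | CCCCCCCC1=CC2=C[C@](O)(C(C)=O)C(=O)C2=CO1 | intermediate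
10 | (R)-3-heptyl-7-hydroxy-7-methyl-6H-isochromene-6,8(7H)-dione | O[C@]1(C)C(=O)C=C2C=C(CCCCCCC)OC=C2C1=O | intermediate
11 | heptylmagnesium bromide (Grignard reagent) | CCCCCCC[Mg]Br | intermediate
12 | octanoic acid | CCCCCCCC(=O)O | intermediate
13 | octanoyl chloride | CCCCCCCC(=O)Cl | intermediate
14 | (R)-3-heptyl-7-methyl-6,8-dioxo-7,8-dihydro-6H-isochromen-7-yl octanoate | CCCCCCCC(=O)O[C@]1(C)C(=O)C=C2C=C(CCCCCCC)OC=C2C1=O | target

**Step count and risks**

Total step count: 8. Longest linear sequence: 6 (Steps 2, 3, 4, 5, 6, 8).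

The three steps most likely to fail:

Step 3 (coupling and ring closure in one flask). The electron-poor enynal may polymerize or close 5-exo before the 6-endo product forms. The fallback sets out from 6 and comes back at 7. The coupling is stopped at 0 °C (Et3N, THF) and 6 is isolated. Electrophilic iodocyclization (I2, NaHCO3, MeCN, 0 °C; Larock-type 6-endo-dig closure, then loss of a proton) gives 3-heptyl-4-iodocyclopenta[c]pyran-7(6H)-one F1. Hydrodeiodination with HCO2Na under Pd(OAc)2/PPh3 catalysis (DMF, 60 °C) returns 7.

Step 5 (asymmetric hydroxylation). The enantioselectivity on this new diketone may be low. The fallback sets out from 8 and comes back at 9. Compound 8 is silylated (TBSOTf, Et3N, CH2Cl2, −78 °C) to 1-[7-(tert-butyldimethylsilyloxy)-3-heptylcyclopenta[c]pyran-6-yl]ethan-1-one F2. Shi asymmetric epoxidation of this silyl enol ether (fructose-derived ketone catalyst of the appropriate hand, Oxone (2KHSO5·KHSO4·K2SO4), K2CO3, MeCN/dimethoxymethane/aqueous buffer, 0 °C; Rubottom-type oxidation with silyl migration) gives (S)-6-acetyl-6-(tert-butyldimethylsilyloxy)-3-heptylcyclopenta[c]pyran-7(6H)-one F3. TBAF/AcOH (THF, 0 °C) frees 9.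

Step 6 (the proposed new ring expansion). Simple 2-hydroxy-2-alkyl-1,3-diones normally contract rather than expand, so the equilibrium may not favour 10; the vicinal-dione isomer may accumulate, or the enantiomeric purity may erode. The fallback uses known chemistry, sets out from 3 and comes back at 10; it makes the hydroxy-dione ring by the established enantioselective oxidative dearomatization of an alkynylbenzaldehyde.
- 4-Bromotoluene is dinitrated (HNO3/H2SO4, 0 → 60 °C) to 5-bromo-2-methyl-1,3-dinitrobenzene F4.
- Reduction (Fe, AcOH/EtOH, 70 °C) gives 5-bromo-2-methylbenzene-1,3-diamine F5.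
- Bis-diazotization (NaNO2, aq. H2SO4, 0 °C) gives 5-bromo-2-methylbenzene-1,3-bis(diazonium) bis(hydrogen sulfate) F6, which is hydrolysed without isolation in boiling dilute H2SO4 to 5-bromo-2-methylbenzene-1,3-diol F7.
- Vilsmeier formylation (POCl3, DMF, then water) gives 6-bromo-2,4-dihydroxy-3-methylbenzaldehyde F8.
- Sonogashira coupling with 3 (PdCl2(PPh3)2, CuI, Et3N, DMF, 60 °C) gives 2,4-dihydroxy-3-methyl-6-(non-1-yn-1-yl)benzaldehyde F9.
- Oxidative dearomatization with [Cu(MeCN)4]PF6, (−)-sparteine and O2 (iPr2NEt, CH2Cl2, −78 → −10 °C) gives the vinylogous acid (S)-2,3-dihydroxy-3-methyl-6-(non-1-yn-1-yl)-4-oxocyclohexa-1,5-diene-1-carbaldehyde F10. The (−)-sparteine sense is given from memory of the non-halogenated azaphilone series and should be checked. F10 has the same spatial arrangement as (R)-10; the descriptor changes only because the priorities change.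
- Buffer-mediated cycloisomerization (aq. KH2PO4/K2HPO4, MeCN, 23 °C) closes the pyran to 10.

Further compounds
F1 | step 3 | 3-heptyl-4-iodocyclopenta[c]pyran-7(6H)-one | CCCCCCCC1=C(I)C2=CCC(=O)C2=CO1
F2 | step 5 | 1-[7-(tert-butyldimethylsilyloxy)-3-heptylcyclopenta[c]pyran-6-yl]ethan-1-one | CCCCCCCC1=CC2=CC(C(C)=O)=C(O[Si](C)(C)C(C)(C)C)C2=CO1
F3 | step 5 | (S)-6-acetyl-6-(tert-butyldimethylsilyloxy)-3-heptylcyclopenta[c]pyran-7(6H)-one | CCCCCCCC1=CC2=C[C@](O[Si](C)(C)C(C)(C)C)(C(C)=O)C(=O)C2=CO1
F4 | step 6 | 5-bromo-2-methyl-1,3-dinitrobenzene | Cc1c([N+](=O)[O-])cc(Br)cc1[N+](=O)[O-]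
F5 | step 6 | 5-bromo-2-methylbenzene-1,3-diamine | Cc1c(N)cc(Br)cc1N
F6 | step 6 | 5-bromo-2-methylbenzene-1,3-bis(diazonium) bis(hydrogen sulfate) | Cc1c([N+]#N)cc(Br)cc1[N+]#N.OS(=O)(=O)[O-].OS(=O)(=O)[O-]
F7 | step 6 | 5-bromo-2-methylbenzene-1,3-diol | Cc1c(O)cc(Br)cc1O
F8 | step 6 | 6-bromo-2,4-dihydroxy-3-methylbenzaldehyde | Cc1c(O)cc(Br)c(C=O)c1O
F9 | step 6 | 2,4-dihydroxy-3-methyl-6-(non-1-yn-1-yl)benzaldehyde | CCCCCCCC#Cc1cc(O)c(C)c(O)c1C=O
F10 | step 6 | (S)-2,3-dihydroxy-3-methyl-6-(non-1-yn-1-yl)-4-oxocyclohexa-1,5-diene-1-carbaldehyde | CCCCCCCC#CC1=CC(=O)[C@@](C)(O)C(O)=C1C=O
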